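**Retrosynthetic overview**
1. The plan rests on the only ring, the 1,2-dioxolane O1–O2–C3–C4–C5. Its C3–O2–O1 segment is a methyl ketone carbon carrying a peroxide. Its C4–C5 segment is the CH2=C of a 1,1-disubstituted alkene that already holds the C5 methyl and the 10-phenyldecyl chain.
2. Acid ⇒ primary alcohol ⇒ benzoate: the C3 acetic acid arm travels as CH2CH2OBz and is raised to the acid level only at the end.
3. Benzoate dioxolane ⇒ racemic triethylsilylperoxy methyl ketal + alkene: a stepwise cationic (3+2) annulation makes C3–C4, then C5–O1. It closes the single ring and sets C3 and C5 under a confined chiral counteranion.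
4. Ketal ⇐ isoprenol (benzoylation, ozonolysis in methanol, O-silylation). Alkene ⇐ 11-phenylundecanoic acid (Weinreb amide, MeMgBr, Wittig methylenation).

Key step: step 7

Assumption: the sense of induction of the chiral anion cannot be predicted, so the catalyst antipode (both derive from commercial (R)- or (S)-BINOL) and its 3,3'-aryl groups would be chosen by screening so that the (3S,5S) isomer 19 is favoured.

**Step 1**
Reactants: 1 3-methylbut-3-en-1-ol (isoprenol); 2 benzoyl chloride
Product: 3 3-methylbut-3-en-1-yl benzoate
Conditions: BzCl, Et3N, DMAP (cat.), CH2Cl2, 0 °C → rt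
Reagents that add atoms: benzoyl chloride, O=C(Cl)c1ccccc1
Why: DMAP-catalysed acylation of an unhindered primary alcohol, in which the alkene is inert and no stereocentre is made.

**Step 2**
Reactants: 3 3-methylbut-3-en-1-yl benzoate
Product: 6 3-hydroperoxy-3-methoxybutyl benzoate (racemic), via primary ozonide 4 (not isolated), via carbonyl oxide 5 (not isolated)
Conditions: O3/O2, MeOH–CH2Cl2 (1:1), −78 °C to faint blue; Ar purge; no reductant; concentrate below 25 °C
Reagents that add atoms: ozone, [O-][O+]=O; methanol, CO
Why: Criegee ozonolysis in a participating solvent, in which the primary ozonide 4 of a 1,1-disubstituted alkene should cleave mainly to the more substituted carbonyl oxide 5 and formaldehyde, methanol traps 5 as the α-methoxy hydroperoxide, and the racemic ketal centre is of no consequence because step 7 erases it.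

**Step 3**
Reactants: 6 3-hydroperoxy-3-methoxybutyl benzoate; 7 chlorotriethylsilane
Product: 8 3-methoxy-3-(triethylsilylperoxy)butyl benzoate (racemic)
Conditions: Et3SiCl, imidazole, DMF, 0 °C → rt; Et3N-deactivated silica
Reagents that add atoms: chlorotriethylsilane, CC[Si](Cl)(CC)CC
Why: standard imidazole-promoted O-silylation of a hydroperoxide, which is more acidic and more nucleophilic than an alcohol, under a base too mild to touch the benzoate or the ketal.

**Step 4**
Reactants: 9 11-phenylundecanoic acid
Product: 11 N-methoxy-N-methyl-11-phenylundecanamide, via acyl imidazolide 10 (not isolated)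
Conditions: CDI, CH2Cl2, rt; then MeNH(OMe)·HCl, rt
Reagents that add atoms: N,O-dimethylhydroxylamine hydrochloride, CNOC.Cl; 1,1'-carbonyldiimidazole, O=C(n1ccnc1)n1ccnc1 (its imidazolyl group stays only in 10)
Why: carbonyldiimidazole activation followed by amidation (Weinreb amide synthesis) on a substrate whose only reactive group is the acid.

**Step 5**
Reactants: 11 N-methoxy-N-methyl-11-phenylundecanamide
Product: 13 12-phenyldodecan-2-one, via magnesium hemiaminal chelate 12 (not isolated)
Conditions: MeMgBr, THF, 0 °C; then 1 M HCl
Reagents that add atoms: methylmagnesium bromide, C[Mg]Br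
Why: Weinreb ketone synthesis, in which the five-membered magnesium chelate 12 persists until the acidic quench and so rules out a second addition.

**Step 6**
Reactants: 13 12-phenyldodecan-2-one
Product: 15 2-methyl-12-phenyldodec-1-ene, via oxaphosphetane 14 (not isolated)
Conditions: Ph3PCH3Br, KOt-Bu, THF, 0 °C → rt
Reagents that add atoms: methyltriphenylphosphonium bromide, C[P+](c1ccccc1)(c1ccccc1)c1ccccc1.[Br-]
Why: Wittig methylenation of an unhindered methyl ketone with the non-stabilised ylide, which fixes the double bond at the former carbonyl carbon and raises no question of geometry or configuration.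

**Step 7**
Reactants: 8 3-methoxy-3-(triethylsilylperoxy)butyl benzoate; 15 2-methyl-12-phenyldodec-1-ene
Product: 19 2-[(3S,5S)-3,5-dimethyl-5-(10-phenyldecyl)-1,2-dioxolan-3-yl]ethyl benzoate, via peroxycarbenium ion 16 (not isolated), via tertiary C5 carbocation 17 (not isolated), via silyloxonium ion 18 (not isolated)
Conditions: 8 (1.5 equiv), confined chiral IDPi acid (BINOL-derived imidodiphosphorimidate, 3,3'-aryl, N-triflyl; 5 mol %), toluene, −78 °C, strictly anhydrous; Et3N quench; silica chromatography to remove any cis isomer
Reagents that add atoms: none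
Why: Proposed new method: the strong acid is silylated by 8 to an Et3Si+/IDPi− pair, which abstracts methoxide from either enantiomer of 8 as Et3SiOMe, so the racemic ketal centre vanishes in the planar peroxycarbenium ion 16 that sits as a contact ion pair in the chiral pocket. The CH2 terminus of 15 adds to C3 (bond C3–C4) to leave the charge on tertiary C5 in 17, the silicon-bearing oxygen O1 collapses on C5 (bond C5–O1) to give silyloxonium ion 18, and 18 returns Et3Si+ to the anion, which turns the cycle over without any further reagent. The one ring closes by lone pair–cation collapse to a five-membered ring, formally 5-endo with respect to the former C4=C5 bond but without the usual stereoelectronic penalty, because an empty p orbital and not a π bond is attacked. The closest known reaction types are the racemic SnCl4- or TiCl4-mediated annulation of triethylsilylperoxy ketals with alkenes to 1,2-dioxolanes and the silylium/IDPi-catalysed enantioselective addition of π-nucleophiles to oxocarbenium ions made from acetals, and what has not been shown is their union. C3 is set by the face of 16 that the anion leaves open (methyl against benzoyloxyethyl) and C5 by the C4–C5 rotamer that the pocket tolerates at the moment of closure (methyl against the linear chain), the wanted result being the (3S,5S) isomer with the two methyl groups trans. The step needs Markovnikov regioselectivity, which the 1,1-disubstitution of 15 secures, and annulation faster than proton loss from 16 or 17, which the ester oxygen placed two carbons away from C3, the nucleofugal silyl group on O1, the non-basic anion and the low temperature should secure.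

**Step 8**
Reactants: 19 2-[(3S,5S)-3,5-dimethyl-5-(10-phenyldecyl)-1,2-dioxolan-3-yl]ethyl benzoate
Product: 20 2-[(3S,5S)-3,5-dimethyl-5-(10-phenyldecyl)-1,2-dioxolan-3-yl]ethanol
Conditions: K2CO3 (0.2 equiv), MeOH–THF (3:1), 0 °C → rt
Reagents that add atoms: none
Why: base-catalysed transesterification (Zemplén-type methanolysis), safe here because C3 and C5 carry no hydrogen, so a Kornblum–DeLaMare fragmentation of the peroxide has no path and both stereocentres stay untouched.

**Step 9**
Reactants: 20 2-[(3S,5S)-3,5-dimethyl-5-(10-phenyldecyl)-1,2-dioxolan-3-yl]ethanol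
Product: 22 andavadoic acid (2-[(3R,5S)-3,5-dimethyl-5-(10-phenyldecyl)-1,2-dioxolan-3-yl]acetic acid), via aldehyde 21 (not isolated)
Conditions: TEMPO (20 mol %), PhI(OAc)2 (2.5 equiv), CH2Cl2–H2O (2:1), 0 °C → rt
Reagents that add atoms: water, O
Why: nitroxyl/oxoammonium-catalysed oxidation of a primary alcohol through aldehyde 21 and its hydrate to the acid in a weakly acidic medium that neither reduces the O–O bond nor promotes β-elimination, with both quaternary centres unable to epimerise (the C3 descriptor changes from S to R only through the change in CIP ranking).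

**Compound list**
1 | 3-methylbut-3-en-1-ol (isoprenol) | C=C(C)CCO | starting material
2 | benzoyl chloride | O=C(Cl)c1ccccc1 | starting material
3 | 3-methylbut-3-en-1-yl benzoate | C=C(C)CCOC(=O)c1ccccc1 | intermediate
4 | 2-(4-methyl-1,2,3-trioxolan-4-yl)ethyl benzoate, primary ozonide (not isolated) | CC1(CCOC(=O)c2ccccc2)COOO1 | intermediate
5 | 3-oxobutyl benzoate O-oxide, carbonyl oxide (not isolated) | CC(CCOC(=O)c1ccccc1)=[O+][O-] | intermediate
6 | 3-hydroperoxy-3-methoxybutyl benzoate (racemic) | COC(C)(CCOC(=O)c1ccccc1)OO | intermediate
7 | chlorotriethylsilane | CC[Si](Cl)(CC)CC | starting material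
8 | 3-methoxy-3-(triethylsilylperoxy)butyl benzoate (racemic) | COC(C)(CCOC(=O)c1ccccc1)OO[Si](CC)(CC)CC | intermediate
9 | 11-phenylundecanoic acid | OC(=O)CCCCCCCCCCc1ccccc1 | starting material
10 | 1-(imidazol-1-yl)-11-phenylundecan-1-one, acyl imidazolide (not isolated) | O=C(CCCCCCCCCCc1ccccc1)n1ccnc1 | intermediate
11 | N-methoxy-N-methyl-11-phenylundecanamide | CON(C)C(=O)CCCCCCCCCCc1ccccc1 | intermediate
12 | bromomagnesium 2-[methoxy(methyl)amino]-12-phenyldodecan-2-olate, chelate (not isolated) | CON(C)C(C)(CCCCCCCCCCc1ccccc1)O[Mg]Br | intermediate
13 | 12-phenyldodecan-2-one | CC(=O)CCCCCCCCCCc1ccccc1 | intermediate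
14 | 4-methyl-2,2,2-triphenyl-4-(10-phenyldecyl)-1,2λ5-oxaphosphetane (not isolated) | CC1(CCCCCCCCCCc2ccccc2)CP(c2ccccc2)(c2ccccc2)(c2ccccc2)O1 | intermediate
15 | 2-methyl-12-phenyldodec-1-ene | C=C(C)CCCCCCCCCCc1ccccc1 | intermediate
16 | [4-(benzoyloxy)butan-2-ylidene](triethylsilyloxy)oxonium, peroxycarbenium ion as its IDPi salt (not isolated) | CC(CCOC(=O)c1ccccc1)=[O+]O[Si](CC)(CC)CC | intermediate
17 | tertiary C5 carbocation with C3 configured as in 19, IDPi salt (not isolated) | C[C+](CCCCCCCCCCc1ccccc1)C[C@](C)(CCOC(=O)c1ccccc1)OO[Si](CC)(CC)CC | intermediate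
18 | O1-triethylsilyl-1,2-dioxolan-1-ium ion with C3 and C5 configured as in 19, IDPi salt (not isolated) | C[C@]1(CCCCCCCCCCc2ccccc2)C[C@](C)(CCOC(=O)c2ccccc2)O[O+]1[Si](CC)(CC)CC | intermediate
19 | 2-[(3S,5S)-3,5-dimethyl-5-(10-phenyldecyl)-1,2-dioxolan-3-yl]ethyl benzoate (methyl groups trans) | C[C@]1(CCCCCCCCCCc2ccccc2)C[C@](C)(CCOC(=O)c2ccccc2)OO1 | intermediate
20 | 2-[(3S,5S)-3,5-dimethyl-5-(10-phenyldecyl)-1,2-dioxolan-3-yl]ethanol | C[C@]1(CCCCCCCCCCc2ccccc2)C[C@](C)(CCO)OO1 | intermediate
21 | 2-[(3R,5S)-3,5-dimethyl-5-(10-phenyldecyl)-1,2-dioxolan-3-yl]acetaldehyde (not isolated) | C[C@]1(CCCCCCCCCCc2ccccc2)C[C@](C)(CC=O)OO1 | intermediate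
22 | andavadoic acid, 2-[(3R,5S)-3,5-dimethyl-5-(10-phenyldecyl)-1,2-dioxolan-3-yl]acetic acid | C[C@]1(CCCCCCCCCCc2ccccc2)C[C@](C)(CC(=O)O)OO1 | target

**Step count**
Total steps: 9. Longest linear sequence: 6 (steps 1–3 or steps 4–6, followed by steps 7–9).

**Three steps most likely to fail**

1. **Step 7.**
   - What may go wrong: weak discrimination between the faces of the planar C3 cation. Free rotation about C4–C5 before closure, since a methyl group and a linear alkyl chain differ little. Proton loss from either cation. Reversible capture of the C3 cation by the benzoate carbonyl. Acid-induced isomerisation or oligomerisation of the alkene.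
   - Fallback: it sets out from 8 and 15 and sorts the stereochemistry after the bond formation instead of during it. The known stoichiometric Lewis acid annulation (SnCl4, CH2Cl2, −78 °C) should deliver the dioxolane without absolute control. Silica chromatography would remove the cis diastereomer rac-2-[(3R,5S)-3,5-dimethyl-5-(10-phenyldecyl)-1,2-dioxolan-3-yl]ethyl benzoate F1. Preparative SFC on a polysaccharide chiral phase, with the benzoate as chromophore and recognition element, would then part 19 from its mirror image 2-[(3R,5R)-3,5-dimethyl-5-(10-phenyldecyl)-1,2-dioxolan-3-yl]ethyl benzoate F2. The fallback returns to the route at 19.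

2. **Step 2.**
   - What may go wrong: cleavage of the primary ozonide in the unwanted direction. Loss of methanol or hydrogen peroxide from the perketal during concentration or chromatography. Slow over-ozonation of the benzoate ring.
   - Fallback: it sets out from 3 and builds the perketal by exchange instead of by carbonyl oxide trapping. Ozonolysis in CH2Cl2 with Me2S work-up would give 3-oxobutyl benzoate F3. Ketalisation with HC(OMe)3, MeOH and catalytic TsOH would give 3,3-dimethoxybutyl benzoate F4. Acid-catalysed perketal exchange of one methoxy group (anhydrous ethereal H2O2, catalytic camphorsulfonic acid, 0 °C) would lead to 6, where the route is rejoined.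

3. **Step 9.**
   - What may go wrong: stalling at the aldehyde level because the lipophilic substrate partitions poorly into the aqueous phase. Ester formation from the hemiacetal of aldehyde and alcohol. Ring opening by β-elimination if the aldehyde lingers.
   - Fallback: it sets out from 20 and splits the oxidation into two nitroxyl-free operations with a different oxidant for each level. Buffered Dess–Martin oxidation (NaHCO3, CH2Cl2, 0 °C) with rapid isolation of aldehyde 21 comes first. A Pinnick oxidation follows (NaClO2, NaH2PO4, 2-methylbut-2-ene, t-BuOH–THF–H2O), which returns to the route at 22.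

**Further compounds**
F1 | step 7 | rac-2-[(3R,5S)-3,5-dimethyl-5-(10-phenyldecyl)-1,2-dioxolan-3-yl]ethyl benzoate (methyl groups cis, one enantiomer drawn) | C[C@]1(CCCCCCCCCCc2ccccc2)C[C@@](C)(CCOC(=O)c2ccccc2)OO1
F2 | step 7 | 2-[(3R,5R)-3,5-dimethyl-5-(10-phenyldecyl)-1,2-dioxolan-3-yl]ethyl benzoate (enantiomer of 19) | C[C@@]1(CCCCCCCCCCc2ccccc2)C[C@@](C)(CCOC(=O)c2ccccc2)OO1
F3 | step 2 | 3-oxobutyl benzoate | CC(=O)CCOC(=O)c1ccccc1
F4 | step 2 | 3,3-dimethoxybutyl benzoate | COC(C)(CCOC(=O)c1ccccc1)OC
F0 | step 9 | none | none
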